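**Plan**
- Retrosynthesis cuts, in this order: (i) the bond from the furan β-carbon to the ketone carbon (seven-membered ring C); (ii) the lactone-conjugated C=C of ring B and the lactone C–O bond; (iii) in ring A, the CH2–C(OAc) bond and the bond from the quaternary carbon carrying the lactone CH2O to the central CH shared by rings A, B and C.
- Cut (iii) divides the skeleton into an acyl fragment (acetoxy carbon, both C-methyl carbons, central CH, furan, ring C chain) and a five-carbon enal (ring CH2, quaternary carbon, lactone carbons).
- Forward: both fragments are made, joined by a radical annulation that builds ring A, then the spiro lactone, ring B (aldol condensation), the two carbinols, and last ring C (furan acylation).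
- Feature used by the key step: the acetoxy carbon is a masked acyl carbon and sits 1,3 to the quaternary carbon, whose CH2O arm is a masked formyl group. The pair is therefore an acyl radical plus a 2-substituted acrolein, and the central CH is the β-carbon of a furyl enone that accepts the resulting radical in a 6-exo closure.
- Stereochemistry: an enantioselective Ireland–Claisen rearrangement sets the two methyl-bearing carbons; these steer the chair transition state of the annulation (central CH and quaternary carbon). The furyl methine is set by equilibration next to the ring B ketone, and the two carbinols by hydride reduction.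

Key step: step 9

Remark 1: the (S,S)-enantiomer of the boron controller is written for step 3; if its facial preference on ester 5 is the opposite one, the (R,R)-enantiomer is used with no other change.
Remark 2: enal 16 is racemic at its carbinol carbon and the furyl methine forms unselectively in step 9; both centres are left unspecified in 18–24. The first is destroyed in step 11, the second equilibrated in step 12. Enone acid 10 is drawn as the E isomer; either geometry serves in step 9.

Step 1
Reactants: 1 tert-butyl(but-3-yn-1-yloxy)dimethylsilane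
Product: 4 (E)-5-[(tert-butyldimethylsilyl)oxy]-3-methylpent-2-en-1-ol, via alkenyldimethylalane 2 (not isolated), via lithium alkenylalanate 3 (not isolated)
Conditions: Me3Al, Cp2ZrCl2 (0.2 equiv), CH2Cl2, 0 °C to rt; then n-BuLi, THF, −78 °C; (CH2O)n, −78 °C to rt
Reagents that add atoms: trimethylaluminium, C[Al](C)C; paraformaldehyde (as formaldehyde), C=O
Why: Zirconium-catalysed syn carboalumination of the terminal alkyne (Negishi carboalumination) places methyl on the internal and aluminium on the terminal carbon, and hydroxymethylation of the alanate with retention should give the (E)-trisubstituted allylic alcohol.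

Step 2
Reactants: 4 (E)-5-[(tert-butyldimethylsilyl)oxy]-3-methylpent-2-en-1-ol
Product: 5 (E)-5-[(tert-butyldimethylsilyl)oxy]-3-methylpent-2-en-1-yl propanoate
Conditions: propionyl chloride, pyridine, DMAP (cat.), CH2Cl2, 0 °C
Reagents that add atoms: propionyl chloride, CCC(=O)Cl
Why: O-acylation of a primary allylic alcohol under nucleophilic catalysis; no stereocentre is involved.

Step 3
Reactants: 5 (E)-5-[(tert-butyldimethylsilyl)oxy]-3-methylpent-2-en-1-yl propanoate
Product: 7 (2S,3R)-5-[(tert-butyldimethylsilyl)oxy]-3-ethenyl-2,3-dimethylpentanoic acid, via boron ketene acetal 6 (not isolated)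
Conditions: (S,S)-2-bromo-4,5-diphenyl-1,3-bis(4-methylphenylsulfonyl)-1,3,2-diazaborolidine (1.2 equiv), i-Pr2NEt, CH2Cl2, −78 °C to rt; aqueous work-up
Reagents that add atoms: none
Why: Enantioselective Ireland–Claisen rearrangement through a chair transition state of the O-boron ketene acetal (enolate methyl cis to O–B, hence equatorial; alkene methyl cis to CH2O, hence axial) should fix the relative configuration of the tertiary and the quaternary centre, while the C2-symmetric boron controller selects the enolate face and so the absolute configuration of both.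

Step 4
Reactants: 7 (2S,3R)-5-[(tert-butyldimethylsilyl)oxy]-3-ethenyl-2,3-dimethylpentanoic acid
Product: 8 (2S,3S)-5-[(tert-butyldimethylsilyl)oxy]-3-formyl-2,3-dimethylpentanoic acid
Conditions: O3, CH2Cl2/MeOH, −78 °C; then Me2S, −78 °C to rt
Reagents that add atoms: ozone, [O-][O+]=O
Why: Ozonolysis with reductive work-up cleaves the only alkene to the α-quaternary aldehyde, which cannot enolise, so both stereocentres are kept; silyl ether and acid are inert.

Step 5
Reactants: 8 (2S,3S)-5-[(tert-butyldimethylsilyl)oxy]-3-formyl-2,3-dimethylpentanoic acid; 9 1-(furan-2-yl)propan-2-one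
Product: 10 (2S,3R,4E)-3-{2-[(tert-butyldimethylsilyl)oxy]ethyl}-5-(furan-2-yl)-2,3-dimethyl-6-oxohept-4-enoic acid
Conditions: piperidine, AcOH, toluene, reflux, Dean–Stark trap
Reagents that add atoms: none
Why: Knoevenagel condensation at the doubly activated furfuryl CH2 of 9 with the non-enolisable aldehyde, driven by azeotropic removal of water, should build the trisubstituted furyl enone; its geometry is of no consequence later.

Step 6
Reactants: 10 (2S,3R,4E)-3-{2-[(tert-butyldimethylsilyl)oxy]ethyl}-5-(furan-2-yl)-2,3-dimethyl-6-oxohept-4-enoic acid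
Product: 11 Se-phenyl (2S,3R,4E)-3-{2-[(tert-butyldimethylsilyl)oxy]ethyl}-5-(furan-2-yl)-2,3-dimethyl-6-oxohept-4-eneselenoate
Conditions: N-(phenylseleno)phthalimide, PBu3, CH2Cl2, 0 °C to rt
Reagents that add atoms: N-(phenylseleno)phthalimide, O=C1c2ccccc2C(=O)N1[Se]c1ccccc1
Why: Redox condensation of the acid with the selenium transfer reagent and the phosphine gives the Se-phenyl selenoester, the standard acyl radical precursor, under neutral conditions that keep the α-stereocentre.

Step 7
Reactants: 12 2-bromo-3,3-diethoxyprop-1-ene; 13 ethyl glyoxylate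
Product: 15 ethyl 3-(diethoxymethyl)-2-hydroxybut-3-enoate (racemic), via 3,3-diethoxyprop-1-en-2-yllithium 14 (not isolated)
Conditions: n-BuLi, Et2O, −78 °C; then 13 (freshly distilled), −78 °C; aq. NH4Cl
Reagents that add atoms: none
Why: Bromine–lithium exchange gives the acrolein α-anion equivalent, which adds to the aldehyde carbonyl of the glyoxylate faster than to its ester; the carbinol centre is racemic and is removed in step 11.

Step 8
Reactants: 15 ethyl 3-(diethoxymethyl)-2-hydroxybut-3-enoate
Product: 16 ethyl 3-formyl-2-hydroxybut-3-enoate (racemic)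
Conditions: 1 M HCl, acetone, 0 °C; used at once
Reagents that add atoms: water, O
Why: Mild acid hydrolysis of the acetal unmasks the 2-substituted acrolein (the product type of a Morita–Baylis–Hillman reaction).

Step 9
Reactants: 11 Se-phenyl selenoester; 16 ethyl 3-formyl-2-hydroxybut-3-enoate (3 equiv)
Product: 20 ring A keto aldehyde, via acyl radical 17 (not isolated), via α-formyl adduct radical 18 (not isolated), via cyclised radical 19 (not isolated)
Conditions: Bu3SnH (1.3 equiv, syringe pump over 8 h), AIBN (0.2 equiv), benzene, 80 °C, 0.01 M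
Reagents that add atoms: none
Why: Bu3Sn• abstracts the phenylseleno group of 11, and the nucleophilic acyl radical 17 (the future acetoxy carbon) adds to the unsubstituted alkene terminus of 16, which forms the CH2–C(=O) bond and leaves the tertiary α-formyl radical 18 at the future quaternary carbon; 18 closes ring A by 6-exo-trig attack on the β-carbon of the furyl enone (the future central CH), and radical 19, stabilised by furan and acetyl, takes hydrogen from Bu3SnH. The closest known reaction type is the tandem intermolecular addition–cyclisation of acyl radicals from Se-phenyl selenoesters, a radical [4+2] annulation. The central CH is set in a chair transition state with the secondary methyl and the enone arm equatorial and the quaternary methyl axial, so its hydrogen ends trans-diaxial to that methyl. At the new quaternary carbon the planar, conjugated formyl group should take the crowded axial site syn to the axial methyl and the sp3 hydroxy-ester arm the equatorial one, which is the arrangement of the angular CH2O and the ring B bond in the target. The step needs addition before decarbonylation (excess 16), cyclisation before hydrogen transfer (slow addition of Bu3SnH) and 6-exo over 7-endo closure, which the fully substituted, radical-stabilising distal alkene carbon secures.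

Step 10
Reactants: 20 ring A keto aldehyde
Product: 22 spiro hydroxy lactone, via hydroxymethyl ester 21 (not isolated)
Conditions: NaBH4 (0.5 equiv), EtOH/CH2Cl2, −78 °C; aq. NH4Cl; then PPTS (cat.), CH2Cl2, rt
Reagents that add atoms: none
Why: Borohydride at −78 °C should reduce the aldehyde far faster than the two ketones and the ester, and the neopentyl alcohol then closes the five-membered lactone on the neighbouring ethyl ester under acid catalysis.

Step 11
Reactants: 22 spiro hydroxy lactone
Product: 23 spiro keto lactone
Conditions: Dess–Martin periodinane, NaHCO3, CH2Cl2, 0 °C to rt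
Reagents that add atoms: none
Why: Dess–Martin oxidation of the α-hydroxy lactone gives the non-enolisable α-keto lactone (ketopantolactone type) and removes the stereorandom carbinol centre.

Step 12
Reactants: 23 spiro keto lactone
Product: 25 tricyclic enone (ring B closed), via aldol adduct 24 (not isolated)
Conditions: DBU (0.5 equiv), CH2Cl2, rt to 40 °C
Reagents that add atoms: none
Why: Intramolecular aldol condensation: the methyl ketone enolate attacks the very electrophilic α-keto lactone carbonyl (six-membered ring) and E1cB loss of water gives the enone conjugated to the lactone; the furyl methine, α to the new ring B ketone, should equilibrate to the equatorial epimer (trans ring fusion), since the axial one clashes 1,3-diaxially with the angular CH2O.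

Step 13
Reactants: 25 tricyclic enone
Product: 26 diol
Conditions: NaBH4, CeCl3·7H2O, MeOH, −78 to 0 °C
Reagents that add atoms: none
Why: Luche 1,2-reduction: axial hydride attack on the ring B enone gives the equatorial allylic alcohol, while the ring A ketone, whose axial face is blocked by the syn-axial angular CH2O and quaternary methyl, is attacked equatorially and gives the axial alcohol.

Step 14
Reactants: 26 diol
Product: 27 diacetate
Conditions: Ac2O (excess), DMAP, pyridine, rt to 40 °C
Reagents that add atoms: acetic anhydride, CC(=O)OC(C)=O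
Why: DMAP-catalysed acylation esterifies both secondary alcohols; the hindered axial one needs the excess reagent and warming.

Step 15
Reactants: 27 diacetate
Product: 28 primary alcohol
Conditions: HF·pyridine, pyridine/THF, 0 °C to rt
Reagents that add atoms: none
Why: Fluoride cleaves the primary silyl ether; the buffered reagent leaves acetates, lactone and furan intact.

Step 16
Reactants: 28 primary alcohol
Product: 29 carboxylic acid
Conditions: TEMPO (0.2 equiv), PhI(OAc)2 (2.5 equiv), MeCN/H2O 1:1, rt
Reagents that add atoms: water, O
Why: Oxoammonium oxidation of the primary alcohol proceeds through the aldehyde hydrate to the acid; no free secondary alcohol is present.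

Step 17
Reactants: 29 carboxylic acid
Product: 31 O-acetyl target (ring C closed), via mixed trifluoroacetic anhydride 30 (not isolated)
Conditions: (CF3CO)2O (3 equiv), CH2Cl2, 0 °C to rt, 0.005 M
Reagents that add atoms: none
Why: Intramolecular Friedel–Crafts acylation of the furan by the mixed anhydride; the tether reaches only the furan carbon next to the existing substituent and should close the seven-membered ketone ring C across two equatorial bonds (trans fusion).

Step 18
Reactants: 31 O-acetyl target
Product: 32 target CNP0182929.1
Conditions: K2CO3 (0.3 equiv), MeOH, 0 °C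
Reagents that add atoms: none
Why: Base-catalysed methanolysis should remove the exposed equatorial allylic acetate much faster than the axial acetate, which is shielded by two syn-axial groups.

**Compound list**
1 | tert-butyl(but-3-yn-1-yloxy)dimethylsilane | C#CCCO[Si](C)(C)C(C)(C)C | starting material
2 | (E)-alkenyldimethylalane from syn carboalumination of 1 | C[Al](C)/C=C(\C)CCO[Si](C)(C)C(C)(C)C | intermediate
3 | lithium (E)-alkenyl(butyl)dimethylalanate | [Li+].CCCC[Al-](C)(C)/C=C(\C)CCO[Si](C)(C)C(C)(C)C | intermediate
4 | (E)-5-[(tert-butyldimethylsilyl)oxy]-3-methylpent-2-en-1-ol | OC/C=C(\C)CCO[Si](C)(C)C(C)(C)C | intermediate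
5 | (E)-5-[(tert-butyldimethylsilyl)oxy]-3-methylpent-2-en-1-yl propanoate | CCC(=O)OC/C=C(\C)CCO[Si](C)(C)C(C)(C)C | intermediate
6 | O-boron ketene acetal of 5 (methyl cis to O–B) carrying the (S,S)-diazaborolidine | C/C=C(\OB1N(S(=O)(=O)c2ccc(C)cc2)[C@@H](c2ccccc2)[C@H](c2ccccc2)N1S(=O)(=O)c1ccc(C)cc1)OC/C=C(\C)CCO[Si](C)(C)C(C)(C)C | intermediate
7 | (2S,3R)-5-[(tert-butyldimethylsilyl)oxy]-3-ethenyl-2,3-dimethylpentanoic acid | CC(C)(C)[Si](C)(C)OCC[C@@](C)([C@@H](C(=O)O)C)C=C | intermediate
8 | (2S,3S)-5-[(tert-butyldimethylsilyl)oxy]-3-formyl-2,3-dimethylpentanoic acid | CC(C)(C)[Si](C)(C)OCC[C@@](C)([C@@H](C(=O)O)C)C=O | intermediate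
9 | 1-(furan-2-yl)propan-2-one | CC(=O)Cc1ccco1 | starting material
10 | (2S,3R,4E)-3-{2-[(tert-butyldimethylsilyl)oxy]ethyl}-5-(furan-2-yl)-2,3-dimethyl-6-oxohept-4-enoic acid | CC(C)(C)[Si](C)(C)OCC[C@@](C)([C@@H](C(=O)O)C)/C=C(\c1ccco1)C(C)=O | intermediate
11 | Se-phenyl selenoester of 10 | CC(C)(C)[Si](C)(C)OCC[C@@](C)([C@@H](C(=O)[Se]c1ccccc1)C)/C=C(\c1ccco1)C(C)=O | intermediate
12 | 2-bromo-3,3-diethoxyprop-1-ene | C=C(Br)C(OCC)OCC | starting material
13 | ethyl glyoxylate | CCOC(=O)C=O | starting material
14 | 3,3-diethoxyprop-1-en-2-yllithium | [Li]C(=C)C(OCC)OCC | intermediate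
15 | ethyl 3-(diethoxymethyl)-2-hydroxybut-3-enoate (racemic) | CCOC(=O)C(O)C(=C)C(OCC)OCC | intermediate
16 | ethyl 3-formyl-2-hydroxybut-3-enoate (racemic) | CCOC(=O)C(O)C(=C)C=O | intermediate
17 | acyl radical from 11 | CC(C)(C)[Si](C)(C)OCC[C@@](C)([C@@H]([C]=O)C)/C=C(\c1ccco1)C(C)=O | intermediate
18 | tertiary α-formyl radical after addition of 17 to 16 | CC(C)(C)[Si](C)(C)OCC[C@@](C)([C@@H](C(=O)C[C](C=O)C(O)C(=O)OCC)C)/C=C(\c1ccco1)C(C)=O | intermediate
19 | ring A radical at the furyl/acetyl-bearing carbon | O=C1C[C@@](C=O)(C(O)C(=O)OCC)[C@H]([C](c2ccco2)C(C)=O)[C@@](C)(CCO[Si](C)(C)C(C)(C)C)[C@@H]1C | intermediate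
20 | ring A keto aldehyde: ethyl 2-hydroxy-2-{1-formyl-2-[1-(furan-2-yl)-2-oxopropyl]-3-[2-(tert-butyldimethylsilyloxy)ethyl]-3,4-dimethyl-5-oxocyclohexyl}acetate; formyl, the C2 arm and both ring methyls on one face (formyl and 3-methyl 1,3-diaxial), H-2 and H-4 on the other; side-chain methines unspecified | O=C1C[C@@](C=O)(C(O)C(=O)OCC)[C@H](C(c2ccco2)C(C)=O)[C@@](C)(CCO[Si](C)(C)C(C)(C)C)[C@@H]1C | intermediate
21 | hydroxymethyl ester: 20 with CHO reduced to CH2OH | O=C1C[C@@](CO)(C(O)C(=O)OCC)[C@H](C(c2ccco2)C(C)=O)[C@@](C)(CCO[Si](C)(C)C(C)(C)C)[C@@H]1C | intermediate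
22 | spiro hydroxy lactone: α-hydroxy γ-lactone spiro-fused to ring A at the quaternary carbon (lactone CH2 axial, syn to the quaternary methyl); ring A ketone, furyl-oxopropyl arm and silyloxyethyl chain as in 20 | O=C1C[C@]2(COC(=O)C2O)[C@H](C(c3ccco3)C(C)=O)[C@@](C)(CCO[Si](C)(C)C(C)(C)C)[C@@H]1C | intermediate
23 | spiro keto lactone: 22 with the carbinol oxidised to the α-keto lactone | O=C1C[C@]2(COC(=O)C2=O)[C@H](C(c3ccco3)C(C)=O)[C@@](C)(CCO[Si](C)(C)C(C)(C)C)[C@@H]1C | intermediate
24 | aldol adduct: ring B closed, tertiary alcohol at the lactone α-carbon | O=C1C[C@@]23COC(=O)C2(O)CC(=O)C(c2ccco2)[C@@H]3[C@@](C)(CCO[Si](C)(C)C(C)(C)C)[C@@H]1C | intermediate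
25 | tricyclic enone: ring B cyclohexenone trans-fused to ring A, α-alkylidene γ-lactone on the angular carbon, equatorial furan-2-yl next to the enone carbonyl, ring A ketone, silyloxyethyl chain | O=C1C[C@@]23COC(=O)C2=CC(=O)[C@@H](c2ccco2)[C@@H]3[C@@](C)(CCO[Si](C)(C)C(C)(C)C)[C@@H]1C | intermediate
26 | diol: axial ring A alcohol (syn to angular CH2O and quaternary methyl) and equatorial allylic ring B alcohol (trans to furyl) | O[C@@H]1C[C@@]23COC(=O)C2=C[C@H](O)[C@@H](c2ccco2)[C@@H]3[C@@](C)(CCO[Si](C)(C)C(C)(C)C)[C@@H]1C | intermediate
27 | diacetate of 26 | CC(=O)O[C@@H]1C[C@@]23COC(=O)C2=C[C@H](OC(C)=O)[C@@H](c2ccco2)[C@@H]3[C@@](C)(CCO[Si](C)(C)C(C)(C)C)[C@@H]1C | intermediate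
28 | primary alcohol: 27 without the silyl group | CC(=O)O[C@@H]1C[C@@]23COC(=O)C2=C[C@H](OC(C)=O)[C@@H](c2ccco2)[C@@H]3[C@@](C)(CCO)[C@@H]1C | intermediate
29 | carboxylic acid: CH2CO2H arm on the quaternary methyl carbon | CC(=O)O[C@@H]1C[C@@]23COC(=O)C2=C[C@H](OC(C)=O)[C@@H](c2ccco2)[C@@H]3[C@@](C)(CC(=O)O)[C@@H]1C | intermediate
30 | mixed trifluoroacetic anhydride of 29 | CC(=O)O[C@@H]1C[C@@]23COC(=O)C2=C[C@H](OC(C)=O)[C@@H](c2ccco2)[C@@H]3[C@@](C)(CC(=O)OC(=O)C(F)(F)F)[C@@H]1C | intermediate
31 | O-acetyl target: the allylic acetate of 32, ring C closed | CC(=O)O[C@@H]1C[C@@]23COC(=O)C2=C[C@H](OC(C)=O)[C@H]2c4occc4C(=O)C[C@@](C)([C@@H]1C)[C@@H]23 | intermediate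
32 | CNP0182929.1 | CC(=O)O[C@@H]1C[C@@]23COC(=O)C2=C[C@H](O)[C@H]2c4occc4C(=O)C[C@@](C)([C@@H]1C)[C@@H]23 | target

**Count and risks**
Total step count: 18. Longest linear sequence: 16 steps (steps 1–6 and 9–18); steps 7–8 make the enal.

Most likely to fail:

1. Step 9. Hydrogen transfer to the first adduct radical, or decarbonylation of the acyl radical, may outrun the congested 6-exo closure, and the facial selectivity at the quaternary carbon may be low. Fallback, from 11 and 16 back to 20: the tin hydride reaction is run at high hydride concentration so that it stops on purpose at the open-chain Giese adduct, the keto aldehyde F1. Ring A is then closed by polar chemistry, an intramolecular Michael addition of the α-formyl carbon to the furyl enone (pyrrolidine/AcOH enamine catalysis, or DBU), which should give 20.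

2. Step 17. Intermolecular acylation at the free furan α-position (oligomerisation) or acid-promoted loss of the allylic acetate may compete with the seven-membered ring closure. Fallback, from 28 back to 31: Dess–Martin oxidation of 28 gives the aldehyde F2; Sc(OTf)3-catalysed intramolecular hydroxyalkylation of the furan β-carbon (a milder electrophile than the acylium equivalent) gives the cyclised furyl carbinol F3; MnO2 oxidation then gives ketone 31.

3. Step 5. The neopentyl aldehyde may condense too slowly, or the ketone may react at its methyl group instead of the furfuryl carbon. Fallback, from 8 and 9 back to 10: 9 is converted into its conjugated lithium enolate with LiN(i-Pr)2 (THF, −78 °C) and added to the lithium carboxylate of 8; the aldol hydroxy acid F4 closes on acidic work-up to the γ-lactone F5, and DBU then expels the carboxylate from the β-position of the ketone (E1cB), which opens the lactone and should return enone acid 10.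

Further compounds
F1 | step 9 | open-chain keto aldehyde (Giese adduct of 17 and 16) | CC(C)(C)[Si](C)(C)OCC[C@@](C)([C@@H](C(=O)CC(C=O)C(O)C(=O)OCC)C)/C=C(\c1ccco1)C(C)=O
F2 | step 17 | aldehyde from alcohol 28 | CC(=O)O[C@@H]1C[C@@]23COC(=O)C2=C[C@H](OC(C)=O)[C@@H](c2ccco2)[C@@H]3[C@@](C)(CC=O)[C@@H]1C
F3 | step 17 | cyclised furyl carbinol (ring C closed, alcohol in place of the ketone) | CC(=O)O[C@@H]1C[C@@]23COC(=O)C2=C[C@H](OC(C)=O)[C@H]2c4occc4C(O)C[C@@](C)([C@@H]1C)[C@@H]23
F4 | step 5 | aldol hydroxy acid from 8 and 9 | CC(C)(C)[Si](C)(C)OCC[C@@](C)([C@@H](C(=O)O)C)C(O)C(c1ccco1)C(C)=O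
F5 | step 5 | γ-lactone of F4 | CC(C)(C)[Si](C)(C)OCC[C@@]1(C)[C@H](C)C(=O)OC1C(c1ccco1)C(C)=O
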